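**Retrosynthetic overview**
1. 27 ⇒ 26 ⇒ vinyl triflate 21 + diene 24. The C9–C11 bond is made last by B-alkyl Suzuki coupling, so the whole side chain arrives in one piece; its E alkene is bought in with 22.
2. 21 ⇒ trans-decalin-2,6-dione 14. The C2 ketone becomes 2α-OAc (SmI2). The C6 ketone gives 7α-OH by enolate oxidation and then 6β-OH by hydride. C9–OTBS becomes the ketone and then the enol triflate, which creates C8=C9.
3. 14 ⇒ spiro-epoxide 9 + isopropenyl cuprate. Ring A is not closed as a six-membered ring. It grows out of the cyclobutane C1–C2–C5–C10 by insertion of C3 and C4 (epoxide opening, retro-aldol, Michael addition).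
4. Enabling feature: C5 is α to the C6 carbonyl, the oxygens at C2 and C6 are 1,5-related through C5, and the quaternary C4 sits β to C2. Hence C2–C5 is a retro-aldol bond of a cyclobutanol and C4–C5 is a Michael bond.
5. Ring order: ring B (from 1, C9 carbinol by CBS reduction) → cyclobutane (allene [2+2], sets C10) → ring A (step 8, sets C4 and C5).

Key step: step 8

Remark: labdane numbering (C1–C10 for the decalin carbons, C11–C16 for the side chain) is used for all intermediates. α means the face opposite to the C10 methyl group. Compounds 1, 5, 10 and 22 are taken as commercial.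

Step 1
Reactants: 1 2-methylcyclohex-2-en-1-one
Product: 2 (S)-2-methylcyclohex-2-en-1-ol
Conditions: (R)-Me-CBS (10 mol%), BH3·SMe2, THF, −20 °C; MeOH
Reagents that add atoms: none
Why: Corey–Bakshi–Shibata reduction, in which the 2-methylalkenyl arm acts as the large ketone substituent so that the (R)-oxazaborolidine should deliver hydride 1,2 to give the S carbinol, the temporary C9 stereocentre from which all others are relayed.

Step 2
Reactants: 2 (S)-2-methylcyclohex-2-en-1-ol
Product: 3 (S)-tert-butyldimethyl[(2-methylcyclohex-2-en-1-yl)oxy]silane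
Conditions: TBSCl, imidazole, DMF, rt
Reagents that add atoms: TBSCl, CC(C)(C)[Si](C)(C)Cl
Why: Imidazole-promoted silylation installs a bulky group, stable to base and oxidants, that will steer the photocycloaddition and the cuprate addition.

Step 3
Reactants: 3 (S)-tert-butyldimethyl[(2-methylcyclohex-2-en-1-yl)oxy]silane
Product: 4 (S)-4-(tert-butyldimethylsilyloxy)-3-methylcyclohex-2-en-1-one
Conditions: Rh2(cap)4 (1 mol%), t-BuOOH (70% aq.), K2CO3, CH2Cl2, rt
Reagents that add atoms: tert-butyl hydroperoxide, CC(C)(C)OO
Why: Rhodium-catalysed allylic C–H oxidation should take the ring CH2 next to the vinylic CH, the least hindered allylic site, and give the enone (C6 carbonyl, C5=C10) without touching the C9 stereocentre.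

Step 4
Reactants: 4 (S)-4-(tert-butyldimethylsilyloxy)-3-methylcyclohex-2-en-1-one; 5 propa-1,2-diene (allene)
Product: 6 cis-fused 5-(TBSO)-6-methyl-8-methylidenebicyclo[4.2.0]octan-2-one, cyclobutane anti to the silyloxy group (C10 methyl β, 9β-OTBS, C1 and C2 on the α face)
Conditions: 5 (excess, condensed), CH2Cl2, hν (medium-pressure Hg lamp, Pyrex filter), −78 °C; then basic Al2O3
Reagents that add atoms: none
Why: Enone–allene [2+2] photocycloaddition, which is head-to-head so that the methylidene carbon (C2) ends on the enone α-carbon C5 and the CH2 (C1) on C10, while A1,2 strain with the ring methyl holds the OTBS group pseudoaxial so that allene should add to the opposite face and set the C10 quaternary centre; alumina converts any trans-fused adduct into the cis isomer.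

Step 5
Reactants: 6 cis-fused methylidene ketone
Product: 7 5-(TBSO)-6-methyl-8-methylidenebicyclo[4.2.0]oct-3-en-2-one (C7=C8 enone)
Conditions: IBX (2.5 equiv), DMSO/fluorobenzene, 70 °C
Reagents that add atoms: none
Why: IBX dehydrogenation through the enol, regiochemically unambiguous because only the C7–C8 pair carries both an α- and a β-hydrogen, and tolerated by the silyl ether and the unconjugated alkene.

Step 6
Reactants: 7 bicyclic enone
Product: 8 5-(TBSO)-4,6-dimethyl-8-methylidenebicyclo[4.2.0]octan-2-one (8α-methyl, trans to 9β-OTBS)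
Conditions: MeLi, CuI, Et2O, 0 °C (gives Me2CuLi); then 7, −78 → −40 °C; aq. NH4Cl
Reagents that add atoms: methyllithium (used as Me2CuLi), [Li]C
Why: Gilman cuprate 1,4-addition, which on 4-silyloxycyclohexenones occurs anti to the vicinal silyloxy group and should therefore give the 8α-methyl ketone, the future C8 methyl and the conformational lock of ring B in step 8.

Step 7
Reactants: 8 methylidene ketone
Product: 9 spiro-epoxide of 8 (oxirane on C2, its CH2 is the future C3, oxygen on the convex face)
Conditions: dimethyldioxirane, acetone, 0 °C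
Reagents that add atoms: dimethyldioxirane, CC1(C)OO1
Why: Epoxidation of the strained 1,1-disubstituted alkene with neutral dimethyldioxirane avoids acid-induced rearrangement of the oxaspirohexane and Baeyer–Villiger oxidation; attack from the convex face is expected, but the spiro centre is lost in step 8.

Step 8
Reactants: 9 spiro-epoxide; 10 isopropenylmagnesium bromide
Product: 14 9β-(TBSO)-4,4,8α,10β-tetramethyl-trans-decalin-2,6-dione (5α-H), via cyclobutanol adduct 11 (not isolated), via deconjugated seco-dione 12 (not isolated), via conjugated seco-dione 13 (not isolated)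
Conditions: 10 (2.4 equiv), CuI (1.2 equiv), THF, −40 °C; add 9, −40 → 0 °C; then t-BuOH, KOt-Bu (0.3 equiv), 0 °C → rt; aq. NH4Cl
Reagents that add atoms: none
Why: Proposed new method: the cuprate opens the spiro-epoxide at its CH2 (the future C3) to give cyclobutoxide 11, which is a strained aldol of the C6 ketone, so that retro-aldol cleavage of the C2–C5 bond releases the ring strain of about 26 kcal/mol and gives the C5 enolate beside a C2 ketone (12), alkoxide moves the isopropenyl double bond into conjugation (13), and C5 then adds to the β,β-dimethyl terminus C4, whereby C3 and C4 are inserted between C2 and C5 and the four-membered ring C1–C2–C5–C10 becomes the six-membered ring A. The closest known reaction types are the retro-aldol opening of 2-acylcyclobutanols in the De Mayo reaction, the alkoxide-accelerated 1,3-shift of 1-vinylcyclobutanols that carry a carbanion-stabilising group, and the second half of a double Michael annulation; new is their coupling to an epoxide opening in one flask. Ring A closes in the 6-endo-trig mode with the enolate double bond C5=C6 exocyclic to the new ring, and no other ring is closed. C10 is not touched, C4 is not stereogenic, and the only new stereocentre C5 remains α to the C6 ketone and is equilibrated by KOt-Bu to the trans-decalin (5α-H), because the equatorial 8α-methyl and 9β-silyloxy groups lock the chair of ring B and a cis fusion would need either the quaternary C4 axial on ring B or a ring flip that sets the C8 methyl syn-axial to C1. The step needs attack at the epoxide and not at the C6 ketone, which the soft organocopper reagent at low temperature secures, and a single fragmentation and closure path, which the substrate secures since C2–C5 is the only bond of the carbinol carbon that is α to a carbonyl, only C5 and not C7 can reach C4 through a six-membered transition state, and the competing bridged aldols are reversible and cannot dehydrate. In one operation the step should thus deliver the C3–C4 unit, the C4 quaternary carbon, the C4–C5 bond, the trans ring fusion and the sterically differentiated C2 and C6 carbonyls from an epoxide that is made in four steps from a monocyclic enone.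

Step 9
Reactants: 14 trans-decalin-2,6-dione
Product: 15 2α-hydroxy-9β-(TBSO)-4,4,8α,10β-tetramethyl-trans-decalin-6-one
Conditions: SmI2 (2.2 equiv), H2O, THF, 0 °C
Reagents that add atoms: none
Why: Single-electron (ketyl) reduction with divalent samarium and water gives the thermodynamically preferred equatorial 2α-alcohol, whereas hydrides would attack the open α face and give the axial 2β-ol, and the C6 carbonyl, wedged against the C4 gem-dimethyl group and shielded by two syn-axial methyls, should react more slowly.

Step 10
Reactants: 15 2α-hydroxy-6-ketone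
Product: 16 2α,7α-dihydroxy-9β-(TBSO)-4,4,8α,10β-tetramethyl-trans-decalin-6-one
Conditions: KN(SiMe3)2 (2.3 equiv), THF, −78 °C; 2-(phenylsulfonyl)-3-phenyloxaziridine, −78 °C; AcOH
Reagents that add atoms: 2-(phenylsulfonyl)-3-phenyloxaziridine, O=S(=O)(c1ccccc1)N1OC1c1ccccc1
Why: Enolate hydroxylation with an N-sulfonyloxaziridine: after the alkoxide has formed, kinetic deprotonation takes the accessible C7–H rather than the hindered tertiary C5–H, and the oxidant should approach the α face because the β face is covered by the axial C10 and C4 methyls, giving the axial 7α-alcohol.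

Step 11
Reactants: 16 2α,7α-dihydroxy-6-ketone
Product: 17 9β-(TBSO)-4,4,8α,10β-tetramethyl-trans-decalin-2α,6β,7α-triol
Conditions: NaBH4, MeOH/THF, 0 °C
Reagents that add atoms: none
Why: Borohydride reduction of the hindered C6 ketone, where axial attack from the β face is blocked by the syn-axial methyls so that hydride should enter from the α face and give the axial 6β-alcohol, trans-diaxial to the 7α-hydroxyl.

Step 12
Reactants: 17 triol
Product: 18 2α,6β,7α-triacetoxy-9β-(TBSO)-4,4,8α,10β-tetramethyl-trans-decalin
Conditions: Ac2O, DMAP, pyridine, 60 °C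
Reagents that add atoms: acetic anhydride, CC(=O)OC(C)=O
Why: DMAP-catalysed peracetylation under forcing conditions esterifies the equatorial 2α- and the axial 6β- and 7α-hydroxyls while the silyl ether at C9 stays in place.

Step 13
Reactants: 18 triacetate silyl ether
Product: 19 2α,6β,7α-triacetoxy-4,4,8α,10β-tetramethyl-trans-decalin-9β-ol
Conditions: aq. HF (48%), MeCN, rt
Reagents that add atoms: none
Why: Acidic fluoride desilylation removes the hindered secondary TBS ether without touching the three acetates.

Step 14
Reactants: 19 triacetoxy alcohol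
Product: 20 2α,6β,7α-triacetoxy-4,4,8α,10β-tetramethyl-trans-decalin-9-one
Conditions: Dess–Martin periodinane, CH2Cl2, 0 °C → rt
Reagents that add atoms: none
Why: Dess–Martin oxidation under neutral conditions gives the C9 ketone and avoids base-induced β-elimination of the C7 acetate.

Step 15
Reactants: 20 triacetoxy ketone
Product: 21 C9 enol triflate of 20 (C8=C9, 2α,6β,7α-triacetate)
Conditions: Tf2O, 2,6-di-tert-butyl-4-methylpyridine, CH2Cl2, 0 °C → rt
Reagents that add atoms: triflic anhydride, O=S(=O)(OS(=O)(=O)C(F)(F)F)C(F)(F)F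
Why: Vinyl triflate formation by O-sulfonylation with Tf2O and deprotonation by a hindered pyridine, a protocol tolerated by acetate esters on neopentyl cyclic ketones; C10 is quaternary, so that only the axial C8–H can be lost and the tetrasubstituted C8=C9 bond is formed regiospecifically.

Step 16
Reactants: 22 (E)-3-methylpent-2-en-4-yn-1-ol
Product: 23 (E)-tert-butyldimethyl[(3-methylpent-2-en-4-yn-1-yl)oxy]silane
Conditions: TBSCl, imidazole, CH2Cl2, rt
Reagents that add atoms: TBSCl, CC(C)(C)[Si](C)(C)Cl
Why: Imidazole-promoted silylation masks the future C15 hydroxyl with a group that can be removed at the end beside three acetates.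

Step 17
Reactants: 23 enyne silyl ether
Product: 24 (E)-tert-butyldimethyl[(3-methylpenta-2,4-dien-1-yl)oxy]silane
Conditions: H2 (1 atm), Pd/CaCO3 poisoned with Pb(OAc)2, quinoline, hexane, rt
Reagents that add atoms: none
Why: Lindlar semihydrogenation of the terminal alkyne stops at the vinyl group and leaves the E trisubstituted alkene unchanged.

Step 18
Reactants: 21 vinyl triflate; 24 diene silyl ether
Product: 26 15-O-TBS ether of the target, via B-alkyl-9-BBN 25 (not isolated)
Conditions: 24, 9-BBN-H, THF, 0 °C → rt; then 21, Pd(dppf)Cl2 (10 mol%), AsPh3, Cs2CO3, DMF/H2O, rt → 45 °C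
Reagents that add atoms: none
Why: Hydroboration of the monosubstituted vinyl group of the diene with 9-BBN-H (anti-Markovnikov, trisubstituted alkene untouched) followed by B-alkyl Suzuki–Miyaura coupling with the vinyl triflate forms the C9–C11 bond with retention of both alkene geometries under mildly basic conditions that the acetates should survive.

Step 19
Reactants: 26 15-O-TBS ether
Product: 27 2α,6β,7α-triacetoxylabda-8,13E-dien-15-ol (target)
Conditions: HF·pyridine, pyridine, THF, 0 °C
Reagents that add atoms: none
Why: Buffered fluoride desilylation frees the primary allylic alcohol at C15 and leaves the three secondary acetates in place.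

**Compound list**
1 | 2-methylcyclohex-2-en-1-one | CC1=CCCCC1=O | starting material
2 | (S)-2-methylcyclohex-2-en-1-ol | CC1=CCCC[C@@H]1O | intermediate
3 | (S)-TBS ether of 2 | CC1=CCCC[C@@H]1O[Si](C)(C)C(C)(C)C | intermediate
4 | (S)-4-(TBSO)-3-methylcyclohex-2-en-1-one | CC1=CC(=O)CC[C@@H]1O[Si](C)(C)C(C)(C)C | intermediate
5 | propa-1,2-diene | C=C=C | starting material
6 | cis-fused 5-(TBSO)-6-methyl-8-methylidenebicyclo[4.2.0]octan-2-one | C=C1C[C@]2(C)[C@@H](O[Si](C)(C)C(C)(C)C)CCC(=O)[C@H]12 | intermediate
7 | 5-(TBSO)-6-methyl-8-methylidenebicyclo[4.2.0]oct-3-en-2-one | C=C1C[C@]2(C)[C@@H](O[Si](C)(C)C(C)(C)C)C=CC(=O)[C@H]12 | intermediate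
8 | 5-(TBSO)-4,6-dimethyl-8-methylidenebicyclo[4.2.0]octan-2-one (8α-methyl) | C=C1C[C@]2(C)[C@@H](O[Si](C)(C)C(C)(C)C)[C@H](C)CC(=O)[C@H]12 | intermediate
9 | spiro-epoxide of 8 | C1O[C@]12C[C@]3(C)[C@@H](O[Si](C)(C)C(C)(C)C)[C@H](C)CC(=O)[C@H]23 | intermediate
10 | isopropenylmagnesium bromide | CC(=C)[Mg]Br | starting material
11 | 8-hydroxy-8-(2-methylallyl) cyclobutanol adduct (formed as its alkoxide) | CC(=C)C[C@]1(O)C[C@]2(C)[C@@H](O[Si](C)(C)C(C)(C)C)[C@H](C)CC(=O)[C@H]12 | intermediate
12 | 4-(TBSO)-3,5-dimethyl-3-(4-methyl-2-oxopent-4-enyl)cyclohexanone (formed as its enolate) | CC(=C)CC(=O)C[C@@]1(C)CC(=O)C[C@@H](C)[C@@H]1O[Si](C)(C)C(C)(C)C | intermediate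
13 | 4-(TBSO)-3,5-dimethyl-3-(4-methyl-2-oxopent-3-enyl)cyclohexanone | CC(C)=CC(=O)C[C@@]1(C)CC(=O)C[C@@H](C)[C@@H]1O[Si](C)(C)C(C)(C)C | intermediate
14 | 9β-(TBSO)-4,4,8α,10β-tetramethyl-trans-decalin-2,6-dione | O=C1CC(C)(C)[C@@H]2C(=O)C[C@@H](C)[C@H](O[Si](C)(C)C(C)(C)C)[C@@]2(C)C1 | intermediate
15 | 2α-hydroxy-6-ketone | O[C@H]1CC(C)(C)[C@@H]2C(=O)C[C@@H](C)[C@H](O[Si](C)(C)C(C)(C)C)[C@@]2(C)C1 | intermediate
16 | 2α,7α-dihydroxy-6-ketone | O[C@H]1CC(C)(C)[C@@H]2C(=O)[C@@H](O)[C@@H](C)[C@H](O[Si](C)(C)C(C)(C)C)[C@@]2(C)C1 | intermediate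
17 | 2α,6β,7α-triol | O[C@H]1CC(C)(C)[C@@H]2[C@H](O)[C@@H](O)[C@@H](C)[C@H](O[Si](C)(C)C(C)(C)C)[C@@]2(C)C1 | intermediate
18 | 2α,6β,7α-triacetate, 9β-OTBS | CC(=O)O[C@H]1CC(C)(C)[C@@H]2[C@H](OC(C)=O)[C@@H](OC(C)=O)[C@@H](C)[C@H](O[Si](C)(C)C(C)(C)C)[C@@]2(C)C1 | intermediate
19 | 2α,6β,7α-triacetoxy-9β-ol | CC(=O)O[C@H]1CC(C)(C)[C@@H]2[C@H](OC(C)=O)[C@@H](OC(C)=O)[C@@H](C)[C@H](O)[C@@]2(C)C1 | intermediate
20 | 2α,6β,7α-triacetoxy-9-ketone | CC(=O)O[C@H]1CC(C)(C)[C@@H]2[C@H](OC(C)=O)[C@@H](OC(C)=O)[C@@H](C)C(=O)[C@@]2(C)C1 | intermediate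
21 | C9 enol triflate (C8=C9) | CC(=O)O[C@H]1CC(C)(C)[C@@H]2[C@H](OC(C)=O)[C@@H](OC(C)=O)C(C)=C(OS(=O)(=O)C(F)(F)F)[C@@]2(C)C1 | intermediate
22 | (E)-3-methylpent-2-en-4-yn-1-ol | C#C/C(C)=C/CO | starting material
23 | TBS ether of 22 | C#C/C(C)=C/CO[Si](C)(C)C(C)(C)C | intermediate
24 | (E)-3-methylpenta-2,4-dienyl TBS ether | C=C/C(C)=C/CO[Si](C)(C)C(C)(C)C | intermediate
25 | B-[(E)-5-(TBSO)-3-methylpent-3-enyl]-9-BBN | CC(C)(C)[Si](C)(C)OC/C=C(C)/CCB1C2CCCC1CCC2 | intermediate
26 | 15-O-TBS ether of the target | CC(=O)O[C@H]1CC(C)(C)[C@@H]2[C@H](OC(C)=O)[C@@H](OC(C)=O)C(C)=C(CC/C(C)=C/CO[Si](C)(C)C(C)(C)C)[C@@]2(C)C1 | intermediate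
27 | 2α,6β,7α-triacetoxylabda-8,13E-dien-15-ol | CC(=O)O[C@H]1CC(C)(C)[C@@H]2[C@H](OC(C)=O)[C@@H](OC(C)=O)C(C)=C(CC/C(C)=C/CO)[C@@]2(C)C1 | target

Total step count: 19. Longest linear sequence: 17 (steps 1–15, 18, 19).

**Steps most likely to fail**

Step 8 (the proposed method). The cascade may stall after the fragmentation, through slow conjugation of the alkene or slow closure onto the hindered β,β-dimethyl terminus. The organometallic may also attack the C6 carbonyl, or the product may reopen by retro-Michael reaction under the alkoxide.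
- The fallback sets out from 9 and comes back at 14.
- It splits the cascade into known reactions and changes the mode of ring closure.
- The cuprate opening is quenched cold with acetic acid, so that cyclobutanol 11 is isolated.
- Catalytic K2CO3 in MeOH then effects the De Mayo-type retro-aldol fragmentation and the conjugation, giving seco-dione 13 as an isolated compound.
- Ring A is closed not through the free enolate but through the enamine of the C6 ketone (pyrrolidine, AcOH, Stork-type intramolecular Michael addition).
- Brief base equilibration at C5 follows. No compound outside the list is made.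

Step 15. The C7 acetate may be lost by β-elimination from the ketone, O-sulfonylation of the neopentyl carbonyl may be too slow, or a cationic methyl shift from C10 may intervene.
- The fallback sets out from 20 and comes back at 26.
- Soft enolisation with TMSOTf and 2,6-lutidine gives the C9 trimethylsilyl enol ether F1.
- Fluoride-triggered sulfonylation with C4F9SO2F and catalytic tetrabutylammonium difluorotriphenylsilicate converts it into the alkenyl nonaflate F2.
- F2 takes the place of 21 in the coupling of step 18.

Step 9. Chemoselectivity may be lost through competing reduction of the C6 carbonyl.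
- The fallback sets out from 14 and comes back at 17.
- It replaces kinetic discrimination by protection.
- The less hindered C2 carbonyl is ketalised (ethylene glycol, PPTS) to the C2 dioxolane F3.
- Enolate hydroxylation as in step 10 gives the 7α-hydroxy ketone F4.
- NaBH4 gives the 6β,7α-diol F5.
- Mild aqueous acid frees the 2-keto-6β,7α-diol F6.
- SmI2/H2O then reduces the only remaining ketone to 17.

Further compounds
F0 | step 8 | none | none
F1 | step 15 | C9 trimethylsilyl enol ether of 20 | CC(=O)O[C@H]1CC(C)(C)[C@@H]2[C@H](OC(C)=O)[C@@H](OC(C)=O)C(C)=C(O[Si](C)(C)C)[C@@]2(C)C1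
F2 | step 15 | C9 alkenyl nonaflate | CC(=O)O[C@H]1CC(C)(C)[C@@H]2[C@H](OC(C)=O)[C@@H](OC(C)=O)C(C)=C(OS(=O)(=O)C(F)(F)C(F)(F)C(F)(F)C(F)(F)F)[C@@]2(C)C1
F3 | step 9 | C2 ethylene ketal of 14 | O1CCOC12CC(C)(C)[C@@H]3C(=O)C[C@@H](C)[C@H](O[Si](C)(C)C(C)(C)C)[C@@]3(C)C2
F4 | step 9 | 7α-hydroxy-6-ketone C2 ketal | O1CCOC12CC(C)(C)[C@@H]3C(=O)[C@@H](O)[C@@H](C)[C@H](O[Si](C)(C)C(C)(C)C)[C@@]3(C)C2
F5 | step 9 | 6β,7α-diol C2 ketal | O1CCOC12CC(C)(C)[C@@H]3[C@H](O)[C@@H](O)[C@@H](C)[C@H](O[Si](C)(C)C(C)(C)C)[C@@]3(C)C2
F6 | step 9 | 6β,7α-dihydroxy-9β-(TBSO)-2-ketone | O=C1CC(C)(C)[C@@H]2[C@H](O)[C@@H](O)[C@@H](C)[C@H](O[Si](C)(C)C(C)(C)C)[C@@]2(C)C1
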